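I wanted to know which way of charging leaves the most cross product after 40 h: everything together, or second substrate or starting material added late.

| flask | starting material | partner | second substrate | remark | time |
|---|---|---|---|---|---|
| spring | 0.40 M | 0.48 M | 0.20 M | run made earlier |  |
| winter | 0.40 M | 0.24 M | 0.20 M | run made earlier |  |
| summer | 0.40 M | 0.36 M | 0.20 M | run made earlier |  |
| autumn | 0.60 M | 0.48 M | 0.20 M | run made earlier |  |
| eta | 0.40 M | 0.480 M | 0.200 M | everything together at the start | 40 h |
| epsilon | 0.40 M | 0.480 M | 0.200 M (fed, over 15 h) | all else is in the flask from the start; the feed brings no volume worth counting | 40 h |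
| delta | 0.40 M (in portions, 2, over 15 h) | 0.480 M | 0.200 M | first portion at the start, last at 15 h | 40 h |
| theta | 0.40 M (fed, over 15 h) | 0.480 M | 0.200 M | all else is in the flask from the start; the feed brings no volume worth counting | 40 h |

| run | time / h | cross product / % | target / % | starting material / % |
|---|---|---|---|---|
| spring | 2.00 | 17.7 | 11.7 | 69.5 |
| spring | 6.00 | 24.2 | 16.3 | 45.2 |
| spring | 12.0 | 27.9 | 15.3 | 27.8 |
| spring | 15.0 | 28.1 | 14.5 | 22.8 |
| spring | 25.0 | 28.9 | 11.0 | 14.1 |
| winter | 4.00 | 27.4 | 7.7 | 63.0 |
| winter | 8.00 | 32.5 | 8.5 | 48.0 |
| winter | 15.0 | 35.1 | 6.5 | 35.3 |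
| winter | 25.0 | 38.9 | 4.2 | 27.6 |
| winter | 50.0 | 39.5 | 1.8 | 21.7 |
| summer | 4.00 | 25.1 | 11.0 | 59.0 |
| summer | 8.00 | 28.7 | 13.1 | 42.6 |
| summer | 15.0 | 31.7 | 11.6 | 29.0 |
| summer | 25.0 | 33.6 | 7.5 | 19.1 |
| summer | 50.0 | 34.3 | 4.1 | 12.1 |
| autumn | 4.00 | 18.4 | 12.7 | 57.6 |
| autumn | 12.0 | 22.9 | 10.5 | 29.5 |
| autumn | 20.0 | 23.7 | 7.9 | 20.7 |
| autumn | 30.0 | 22.6 | 4.2 | 14.4 |
| autumn | 50.0 | 23.9 | 2.6 | 11.0 |

(each reading ± 0.5 percentage points)

- what was read earlier has a scatter of 0.5 percentage points, one standard deviation
- a reading or a percentage of target counts all its forms, free or not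

- the flask that comes out highest in amount of cross product, in percent of the starting material charged; "all alike" if 1.5 percentage points covers them all (eta / epsilon / delta / theta / all alike)
- amount of cross product at the end, in percent of the starting material charged, eta
- amount of cross product at the end, in percent of the starting material charged, epsilon
- amount of cross product at the end, in percent of the starting material charged, delta
- amount of cross product at the end, in percent of the starting material charged, theta

I followed one molecule of second substrate. Cross product levelled off lower with more partner, 28.9% in spring against 39.5% in winter, so I assumed a fork, with starting material on one side and a partner-driven loss on the other, both first order in the molecule. Its chance φ of becoming cross product reads as the last cross product per second substrate charged: 0.578 in spring, 0.790 in winter, 0.686 in summer and 0.717 in autumn. Dividing the odds φ/(1−φ) by the charged ratio r = [starting material]/[partner] gave 1.64, 2.26, 1.97 and 2.03. Their mean, 1.97, is my selectivity factor S, the odds of cross product per unit of r.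

Eta repeats spring, so I took 28.9%. Delta starts at r = 0.417, which gives 22.6%. For epsilon I used spring's starting material at 6.00 h with partner at its charge: r = 0.377, giving 21.3%.

Theta took a chain. On the fork, spring's first reading implies 0.122 M of second substrate consumed by 2.00 h, hence a partner-driven loss rate 0.200 h⁻¹ and a lifetime τ against that loss of 5.00 h. Starting material decayed at 0.182 h⁻¹ in spring and theta's feed brings 0.0267 M h⁻¹, so I put theta's [starting material] at τ at 0.0876 M, giving 13.2%. The weak link was that single moment, since survivors meet more starting material. Feed over spring's decay rate, a second estimate of theta's [starting material], is 0.147 M, giving 18.8%. For theta I committed to the middle, 16.0%.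

The forecast also named eta: 29% (28% to 30%), epsilon 26% (20% to 31%), delta 19% (15% to 24%), theta 13% (9% to 20%), on the ground that “second substrate is being lost in a partner-dependent side reaction”. It put epsilon above delta; I put delta above epsilon.

The flasks gave 29.5% in eta, 25.5% in epsilon, 22.5% in delta and 16.9% in theta, each inside the forecast's range, with eta highest. Theta thus turned about a third of its second substrate into cross product. Its mean [starting material] over the first 15 h was 0.132 M; with S and partner at its charge, that gives φ = 0.352, or 17.6% of the starting material.

    starting material + target → side product (k = 0.648 M⁻¹ h⁻¹)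
    second substrate + target ⇌ idle adduct, settled at all times (K = 10.5 M⁻¹)
    partner → decomposed reagent (k = 0.0499 h⁻¹)
    starting material + partner → target (k = 0.177 M⁻¹ h⁻¹)
    starting material + second substrate → cross product (k = 0.833 M⁻¹ h⁻¹)
    second substrate + partner → second product (k = 0.449 M⁻¹ h⁻¹)

A neighbour of theta holds 0.080 M of second substrate. The same φ gives 7.05%; the computed flask gave 6.24%.

(All runs stem from a simulated flask from invented constants; the scatter is artificial.)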